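**Retrosynthetic overview**
Feature: on ring A of the isoflavone, C6 carries ArCH2(C1'')–CH(OH)(C2'')–C(CH3)(C3'')=CH2(C4''). This isopropenyl carbinol is the 1,3-transposed form of an (E)-4-aryl-2-methylbut-2-en-1-ol, so C2'' can be set by hydroxyl-directed epoxidation of a C2''=C3'' bond, and the hydroxyl on C4'' keeps the oxidant off the C8 prenyl alkene.
Disconnections, backwards: four aryl O–Si bonds (fluoride); the C3''–O bond of a C2''/C3'' oxirane with loss of iodide from C4'' (zinc); C4''–I from C4''–OH; the two oxirane C–O bonds (titanium–tartrate epoxidation).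
Further back: C4''–OH from the (E)-enal; the C2''=C3'' bond by cross-metathesis of a 6-allyl group with methacrolein; the C6–allyl and C8–prenyl bonds by sigmatropic transfer from O5 (prenyl ether: Claisen–Cope to C8; then allyl ether: ortho-Claisen to C6).
Ring order: rings A (phloroglucinol) and B (3,4-dihydroxyphenylacetic acid) are bought; ring C (pyranone) is closed in step 1; the oxirane is closed in step 10 and opened again in step 12.

Key step: step 10

Remark: isoflavone numbering is used, the C6 side chain is numbered C1'' (benzylic CH2) to C4'', TBS = tert-butyldimethylsilyl, and the target is taken as the (2''R) enantiomer that the SMILES encodes.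

**Route**

Step 1
Reactants: 1 phloroglucinol; 2 3,4-dihydroxyphenylacetic acid
Product: 4 orobol (5,7,3',4'-tetrahydroxyisoflavone), via deoxybenzoin 3 (not isolated)
Conditions: BF3·OEt2 (solvent), 85 °C; then DMF, MsCl, 55 → 90 °C; then water
Reagents that add atoms: N,N-dimethylformamide CN(C)C=O
Why: Friedel–Crafts (Nencki-type) C-acylation of the symmetrical triphenol gives deoxybenzoin 3, whose boron-chelated enol is C-formylated at the benzylic carbon by the DMF/MsCl Vilsmeier-type reagent and closes ring C by attack of the ortho phenol on the aminomethylene carbon with loss of dimethylamine, an established one-pot isoflavone annulation that tolerates free phenols.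

Step 2
Reactants: 4 orobol
Product: 5 orobol 7,3',4'-tris(TBS) ether (5-OH free)
Conditions: TBSCl (3.5 equiv), imidazole (7 equiv), DMF, 0 °C → rt
Reagents that add atoms: tert-butyldimethylsilyl chloride CC(C)(C)[Si](C)(C)Cl
Why: Imidazole-mediated O-silylation caps the three acidic phenols (O7, O3', O4'), whereas the 5-OH, hydrogen-bonded to the C4 carbonyl, is unreactive towards the silyl chloride at room temperature and stays free as the handle for both C–C bond formations.

Step 3
Reactants: 5 orobol 7,3',4'-tris(TBS) ether; 6 3-methylbut-2-en-1-ol (prenyl alcohol)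
Product: 7 5-O-prenylorobol 7,3',4'-tris(TBS) ether
Conditions: PPh3, DIAD, THF, 0 °C → rt
Reagents that add atoms: none
Why: Mitsunobu etherification, in which the chelated 5-OH (the only acidic proton left) displaces the primary allylic oxyphosphonium group by SN2 under neutral conditions that do not endanger the base-labile aryl silyl ethers, as is known for 5-O-prenylation of 7-O-protected flavonoids.

Step 4
Reactants: 7 5-O-prenylorobol 7,3',4'-tris(TBS) ether
Product: 10 8-prenylorobol 7,3',4'-tris(TBS) ether, via ortho-dienone 8 (not isolated), via para-dienone 9 (not isolated)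
Conditions: Eu(fod)3 (fod = 6,6,7,7,8,8,8-heptafluoro-2,2-dimethyloctane-3,5-dionate; 10 mol %), CHCl3, 65 °C, sealed tube
Reagents that add atoms: none
Why: Lewis-acid-catalysed para-Claisen–Cope rearrangement, in which trivalent europium chelated between the C4 carbonyl and O5 accelerates the [3,3] shift to C6, and the congested reverse-prenyl dienone 8 (squeezed between C5=O and the C7 silyloxy group) undergoes a second [3,3] (Cope) shift to C8 before it can enolise, so that dienone 9 aromatises to the linear 8-prenyl phenol, as established for 5-O-prenyl flavonoids.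

Step 5
Reactants: 10 8-prenylorobol 7,3',4'-tris(TBS) ether; 11 prop-2-en-1-ol (allyl alcohol)
Product: 12 5-O-allyl-8-prenylorobol 7,3',4'-tris(TBS) ether
Conditions: PPh3, DIAD, THF, 0 °C → rt
Reagents that add atoms: none
Why: Mitsunobu etherification of the regenerated chelated 5-OH (still flanked by C6–H) with a primary allylic alcohol, by the same reasoning as in step 3.

Step 6
Reactants: 12 5-O-allyl-8-prenylorobol 7,3',4'-tris(TBS) ether
Product: 14 6-allyl-8-prenylorobol 7,3',4'-tris(TBS) ether, via ortho-dienone 13 (not isolated)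
Conditions: N,N-diethylaniline, 185 °C, argon, sealed tube
Reagents that add atoms: none
Why: Thermal aromatic Claisen rearrangement, in which C6 is the only ortho position of O5 that can rearomatise (C4a is a ring-fusion carbon) and the para position C8 is blocked, so the [3,3] shift delivers the allyl group to C6 and the 6-H dienone 13 enolises at once in the basic solvent, the terminal CH2 of the ether becoming the benzylic C1''.

Step 7
Reactants: 14 6-allyl-8-prenylorobol 7,3',4'-tris(TBS) ether
Product: 15 6-allyl-8-prenylorobol 5,7,3',4'-tetrakis(TBS) ether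
Conditions: TBSOTf (1.5 equiv), 2,6-lutidine (3 equiv), CH2Cl2, 0 °C → rt
Reagents that add atoms: tert-butyldimethylsilyl trifluoromethanesulfonate CC(C)(C)[Si](C)(C)OS(=O)(=O)C(F)(F)F
Why: O-Silylation with the silyl triflate, which is electrophilic enough for the hydrogen-bonded and doubly flanked 5-OH, gives the fully protected arene so that neither the later primary alcohol nor titanium finds a free phenol (the product is handled on base-washed silica because this silyl ether lies peri to the carbonyl).

Step 8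
Reactants: 15 6-allyl-8-prenylorobol tetrakis(TBS) ether; 16 methacrolein (2-methylprop-2-enal)
Product: 17 6-[(E)-3-methyl-4-oxobut-2-enyl]-8-prenylorobol tetrakis(TBS) ether
Conditions: second-generation Grubbs catalyst (H2IMes)(PCy3)Cl2Ru=CHPh (5 mol %), 16 (10 equiv), 1,4-benzoquinone (10 mol %), CH2Cl2, 40 °C
Reagents that add atoms: none
Why: Olefin cross-metathesis of the terminal allyl alkene with the 1,1-disubstituted enal (in excess) releases ethene and gives the trisubstituted enal with (E) geometry under thermodynamic control, as is usual for methacrolein, while the trisubstituted prenyl alkene enters the catalytic cycle much more slowly and benzoquinone suppresses ruthenium-hydride migration of the allyl double bond.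

Step 9
Reactants: 17 6-[(E)-3-methyl-4-oxobut-2-enyl]-8-prenylorobol tetrakis(TBS) ether
Product: 18 6-[(E)-4-hydroxy-3-methylbut-2-enyl]-8-prenylorobol tetrakis(TBS) ether
Conditions: NaBH4, CeCl3·7H2O, MeOH/THF 1:1, −40 °C, 20 min; pH 7 buffer
Reagents that add atoms: none
Why: Luche 1,2-reduction, in which the cerium-activated aldehyde is reduced within minutes at low temperature, much faster than the hindered vinylogous-ester carbonyl of ring C or conjugate addition, and the (E)-trisubstituted alkene is carried unchanged into allylic alcohol 18.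

Step 10
Reactants: 18 6-[(E)-4-hydroxy-3-methylbut-2-enyl]-8-prenylorobol tetrakis(TBS) ether
Product: 19 6-{[(2R,3R)-3-(hydroxymethyl)-3-methyloxiran-2-yl]methyl}-8-prenylorobol tetrakis(TBS) ether
Conditions: Ti(OiPr)4 (0.2 equiv), D-(−)-diethyl tartrate (0.24 equiv), t-BuOOH (2 equiv, anhydrous in decane), 4 Å molecular sieves, CH2Cl2, −20 °C; quench with aq citric acid/FeSO4
Reagents that add atoms: tert-butyl hydroperoxide CC(C)(C)OO
Why: Katsuki–Sharpless asymmetric epoxidation: the primary C4''–OH and tert-butyl hydroperoxide exchange for isopropoxide on the tartrate-bridged dimer of tetravalent titanium, and the titanium-bound peroxide oxygen is passed to the C2''=C3'' bond inside this complex. The oxirane closes by one concerted, stereospecific syn oxygen-atom transfer (a [2+1] addition forming both C–O bonds together, with no open intermediate), so the (E) geometry becomes the trans relation of CH2OH and CH2Ar. The closest precedent is the epoxidation of (E)-2-methyl-2-alken-1-ols such as (E)-2-methyl-3-phenylprop-2-en-1-ol, a fast and highly enantioselective substrate class. Both new stereocentres (C2'' R and C3'' R) are fixed by the tartrate: the (S,S)-configured D-(−)-ester exposes the alkene face that leads to the (2R,3R)-epoxy alcohol, the L-(+)-ester being known to give the (2S,3S) series. The step needs chemoselectivity for the chain alkene over the equally electron-rich C8 prenyl alkene and the C2=C3 bond of ring C; only the alkene tethered to titanium through its own hydroxyl is activated, and all four phenols are silylated so that no other site binds the metal. The work-up is kept non-basic so that the aryl silyl ethers survive.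

Step 11
Reactants: 19 6-{[(2R,3R)-3-(hydroxymethyl)-3-methyloxiran-2-yl]methyl}-8-prenylorobol tetrakis(TBS) ether
Product: 20 6-{[(2R,3S)-3-(iodomethyl)-3-methyloxiran-2-yl]methyl}-8-prenylorobol tetrakis(TBS) ether
Conditions: PPh3, imidazole, I2, CH2Cl2, 0 °C, dark
Reagents that add atoms: iodine [I][I]
Why: Garegg–Samuelsson (Appel-type) iodination, in which the primary alcohol is activated as its alkoxyphosphonium ion and displaced by iodide by SN2 at C4'' under imidazole buffering (the phosphine–iodine complex is formed first so that no free iodine meets the prenyl alkene), no stereocentre being touched and the descriptor of C3'' changing from R to S only because CH2I outranks the ring carbon.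

Step 12
Reactants: 20 6-{[(2R,3S)-3-(iodomethyl)-3-methyloxiran-2-yl]methyl}-8-prenylorobol tetrakis(TBS) ether
Product: 21 6-[(2R)-2-hydroxy-3-methylbut-3-enyl]-8-prenylorobol tetrakis(TBS) ether
Conditions: Zn dust (activated, 10 equiv), EtOH, 60 °C; then aq NH4Cl
Reagents that add atoms: none
Why: Zinc-mediated reductive β-elimination (Boord-type opening of a 2,3-epoxy iodide), in which zerovalent zinc inserts into the C4''–I bond and the organozinc expels the neighbouring epoxide oxygen, breaking the tertiary C3''–O bond and forming the C3''=C4'' alkene, whereas the C2''–O bond is not involved and C2'' keeps its (R) configuration.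

Step 13
Reactants: 21 6-[(2R)-2-hydroxy-3-methylbut-3-enyl]-8-prenylorobol tetrakis(TBS) ether
Product: 22 6-[(2R)-2-hydroxy-3-methylbut-3-enyl]-8-prenylorobol (CNP0305771.1)
Conditions: Bu4NF (5 equiv), AcOH (5 equiv), THF, 0 °C → rt, argon; pH 6 phosphate buffer
Reagents that add atoms: none
Why: Fluoride-mediated cleavage of the four aryl O–Si bonds (driven by Si–F bond formation) under acetic acid buffering frees all phenols without mineral acid, which would cyclise the prenyl and isopropenyl groups onto the ortho phenols, and without strongly basic conditions, which would expose the catechol to oxidation.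

**Compound list**
1 | phloroglucinol | Oc1cc(O)cc(O)c1 | starting material
2 | 3,4-dihydroxyphenylacetic acid | OC(=O)Cc1ccc(O)c(O)c1 | starting material
3 | deoxybenzoin: 2-(3,4-dihydroxyphenyl)-1-(2,4,6-trihydroxyphenyl)ethanone (not isolated) | O=C(Cc1ccc(O)c(O)c1)c1c(O)cc(O)cc1O | intermediate
4 | orobol (5,7,3',4'-tetrahydroxyisoflavone) | O=c1c(-c2ccc(O)c(O)c2)coc2cc(O)cc(O)c12 | intermediate
5 | orobol 7,3',4'-tris(TBS) ether | O=c1c(-c2ccc(O[Si](C)(C)C(C)(C)C)c(O[Si](C)(C)C(C)(C)C)c2)coc2cc(O[Si](C)(C)C(C)(C)C)cc(O)c12 | intermediate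
6 | 3-methylbut-2-en-1-ol (prenyl alcohol) | CC(C)=CCO | starting material
7 | 5-O-prenylorobol 7,3',4'-tris(TBS) ether | O=c1c(-c2ccc(O[Si](C)(C)C(C)(C)C)c(O[Si](C)(C)C(C)(C)C)c2)coc2cc(O[Si](C)(C)C(C)(C)C)cc(OCC=C(C)C)c12 | intermediate
8 | ortho-dienone: 6-(2-methylbut-3-en-2-yl)-6H-chromene-4,5-dione tautomer (not isolated) | C=CC(C)(C)C1C(=O)C2=C(OC=C(c3ccc(O[Si](C)(C)C(C)(C)C)c(O[Si](C)(C)C(C)(C)C)c3)C2=O)C=C1O[Si](C)(C)C(C)(C)C | intermediate
9 | para-dienone: 8-prenyl-8H-chromene-4,5-dione tautomer (not isolated) | CC(C)=CCC1C(O[Si](C)(C)C(C)(C)C)=CC(=O)C2=C1OC=C(c1ccc(O[Si](C)(C)C(C)(C)C)c(O[Si](C)(C)C(C)(C)C)c1)C2=O | intermediate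
10 | 8-prenylorobol 7,3',4'-tris(TBS) ether | CC(C)=CCc1c(O[Si](C)(C)C(C)(C)C)cc(O)c2c(=O)c(-c3ccc(O[Si](C)(C)C(C)(C)C)c(O[Si](C)(C)C(C)(C)C)c3)coc12 | intermediate
11 | prop-2-en-1-ol (allyl alcohol) | C=CCO | starting material
12 | 5-O-allyl-8-prenylorobol 7,3',4'-tris(TBS) ether | CC(C)=CCc1c(O[Si](C)(C)C(C)(C)C)cc(OCC=C)c2c(=O)c(-c3ccc(O[Si](C)(C)C(C)(C)C)c(O[Si](C)(C)C(C)(C)C)c3)coc12 | intermediate
13 | ortho-dienone: 6-allyl-8-prenyl-6H-chromene-4,5-dione tautomer (not isolated) | C=CCC1C(=O)C2=C(OC=C(c3ccc(O[Si](C)(C)C(C)(C)C)c(O[Si](C)(C)C(C)(C)C)c3)C2=O)C(CC=C(C)C)=C1O[Si](C)(C)C(C)(C)C | intermediate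
14 | 6-allyl-8-prenylorobol 7,3',4'-tris(TBS) ether | C=CCc1c(O[Si](C)(C)C(C)(C)C)c(CC=C(C)C)c2occ(-c3ccc(O[Si](C)(C)C(C)(C)C)c(O[Si](C)(C)C(C)(C)C)c3)c(=O)c2c1O | intermediate
15 | 6-allyl-8-prenylorobol 5,7,3',4'-tetrakis(TBS) ether | C=CCc1c(O[Si](C)(C)C(C)(C)C)c(CC=C(C)C)c2occ(-c3ccc(O[Si](C)(C)C(C)(C)C)c(O[Si](C)(C)C(C)(C)C)c3)c(=O)c2c1O[Si](C)(C)C(C)(C)C | intermediate
16 | methacrolein (2-methylprop-2-enal) | C=C(C)C=O | starting material
17 | 6-[(E)-3-methyl-4-oxobut-2-enyl]-8-prenylorobol tetrakis(TBS) ether | O=C/C(C)=C/Cc1c(O[Si](C)(C)C(C)(C)C)c(CC=C(C)C)c2occ(-c3ccc(O[Si](C)(C)C(C)(C)C)c(O[Si](C)(C)C(C)(C)C)c3)c(=O)c2c1O[Si](C)(C)C(C)(C)C | intermediate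
18 | 6-[(E)-4-hydroxy-3-methylbut-2-enyl]-8-prenylorobol tetrakis(TBS) ether | OC/C(C)=C/Cc1c(O[Si](C)(C)C(C)(C)C)c(CC=C(C)C)c2occ(-c3ccc(O[Si](C)(C)C(C)(C)C)c(O[Si](C)(C)C(C)(C)C)c3)c(=O)c2c1O[Si](C)(C)C(C)(C)C | intermediate
19 | 6-{[(2R,3R)-3-(hydroxymethyl)-3-methyloxiran-2-yl]methyl}-8-prenylorobol tetrakis(TBS) ether | OC[C@@]1(C)O[C@@H]1Cc1c(O[Si](C)(C)C(C)(C)C)c(CC=C(C)C)c2occ(-c3ccc(O[Si](C)(C)C(C)(C)C)c(O[Si](C)(C)C(C)(C)C)c3)c(=O)c2c1O[Si](C)(C)C(C)(C)C | intermediate
20 | 6-{[(2R,3S)-3-(iodomethyl)-3-methyloxiran-2-yl]methyl}-8-prenylorobol tetrakis(TBS) ether | IC[C@@]1(C)O[C@@H]1Cc1c(O[Si](C)(C)C(C)(C)C)c(CC=C(C)C)c2occ(-c3ccc(O[Si](C)(C)C(C)(C)C)c(O[Si](C)(C)C(C)(C)C)c3)c(=O)c2c1O[Si](C)(C)C(C)(C)C | intermediate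
21 | 6-[(2R)-2-hydroxy-3-methylbut-3-enyl]-8-prenylorobol tetrakis(TBS) ether | C=C(C)[C@H](O)Cc1c(O[Si](C)(C)C(C)(C)C)c(CC=C(C)C)c2occ(-c3ccc(O[Si](C)(C)C(C)(C)C)c(O[Si](C)(C)C(C)(C)C)c3)c(=O)c2c1O[Si](C)(C)C(C)(C)C | intermediate
22 | 6-[(2R)-2-hydroxy-3-methylbut-3-enyl]-8-prenylorobol (CNP0305771.1) | C=C(C)[C@H](O)Cc1c(O)c(CC=C(C)C)c2occ(-c3ccc(O)c(O)c3)c(=O)c2c1O | target

**Step count and risk**
Total step count: 13. Longest linear sequence: 13 steps (1 and 2 to 22; 6, 11 and 16 are bought and enter directly).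

Step 10 (key step). What may go wrong: erosion of enantioface selectivity, because the chromone carbonyl and the four silyloxy groups compete with the tartrate for titanium and a tartrate-free titanium peroxide epoxidises without facial bias; slow turnover would also let the prenyl alkene be oxidised. Fallback, setting out from 21 and returning at 21: material of insufficient enantiomeric purity is carried through steps 11 and 12. The carbinol of 21 is then oxidised with Dess–Martin periodinane/NaHCO3 (CH2Cl2, 0 °C) to the isopropenyl ketone 6-(3-methyl-2-oxobut-3-enyl)-8-prenylorobol tetrakis(TBS) ether F1. F1 is reduced by Corey–Bakshi–Shibata reduction with (S)-2-methyl-CBS-oxazaborolidine and catecholborane (toluene, −78 °C). With the isopropenyl group acting as the larger ketone substituent, hydride should arrive on the face that gives the (R)-carbinol. The stereocentre is thus set by reagent-controlled ketone reduction instead of alkene oxidation, and the route is rejoined at 21 before step 13.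

Step 8. What may go wrong: the ruthenium carbene also engages the C8 prenyl alkene (loss of isobutene and a second enal), or a ruthenium hydride moves the allyl double bond into conjugation with ring A. Fallback, setting out from 5 and returning at 17: the chain is finished before any prenyl group is present.
- Mitsunobu reaction of 5 with 11 gives 5-O-allylorobol 7,3',4'-tris(TBS) ether F2.
- Heating as in step 6 gives, through the 6-allyl ortho-dienone F3, 6-allylorobol 7,3',4'-tris(TBS) ether F4.
- Cross-metathesis of F4 with 16 as in step 8, now without a competing alkene, gives 6-[(E)-3-methyl-4-oxobut-2-enyl]orobol 7,3',4'-tris(TBS) ether F5.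
- Mitsunobu reaction of F5 with 6 gives the 5-O-prenyl ether of this enal F6.
- On heating with Eu(fod)3 the blocked ortho position cannot enolise, so the 6,6-disubstituted ortho-dienone F7 must hand the 1,1-dimethylallyl group on to C8 (8-prenyl para-dienone F8). The enal-bearing chain should not migrate, since that would break its conjugation and create a quaternary carbon on C8. Enolisation gives 6-[(E)-3-methyl-4-oxobut-2-enyl]-8-prenylorobol 7,3',4'-tris(TBS) ether F9.
- Silylation of F9 as in step 7 returns to 17.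

Step 4. What may go wrong: enolisation of ortho-dienone 8 before the Cope shift (which ends at the 6-(1,1-dimethylallyl) phenol), or Lewis-acid cleavage of the prenyl ether. Fallback, setting out from 5 and returning at 14: both carbon substituents are introduced by cross-coupling instead of sigmatropic shifts.
- Iodination of 5 with benzyltrimethylammonium dichloroiodate (BnMe3N+ ICl2−) and CaCO3 in CH2Cl2–MeOH, which goes ortho to the free chelated 5-OH in 5-hydroxy-7-alkoxychromones, gives 6-iodoorobol 7,3',4'-tris(TBS) ether F10. The position of the iodine is to be confirmed by HMBC before going on.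
- N-Bromosuccinimide (DMF, 0 °C) fills the last free position of ring A and gives 8-bromo-6-iodoorobol 7,3',4'-tris(TBS) ether F11.
- Stille coupling with allyltributylstannane (CH2=CHCH2SnBu3; Pd(PPh3)4, DMF, 80 °C) takes place at the more reactive C–I bond and gives 6-allyl-8-bromoorobol 7,3',4'-tris(TBS) ether F12.
- A second Stille coupling with tributyl(3-methylbut-2-enyl)stannane (Me2C=CHCH2SnBu3; Pd(PPh3)4, DMF, 100 °C) at the C–Br bond gives 14, where the route is rejoined; compounds 7, 10 and 12 are bypassed.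

**Further compounds**
F1 | step 10 | 6-(3-methyl-2-oxobut-3-enyl)-8-prenylorobol tetrakis(TBS) ether | C=C(C)C(=O)Cc1c(O[Si](C)(C)C(C)(C)C)c(CC=C(C)C)c2occ(-c3ccc(O[Si](C)(C)C(C)(C)C)c(O[Si](C)(C)C(C)(C)C)c3)c(=O)c2c1O[Si](C)(C)C(C)(C)C
F2 | step 8 | 5-O-allylorobol 7,3',4'-tris(TBS) ether | C=CCOc1cc(O[Si](C)(C)C(C)(C)C)cc2occ(-c3ccc(O[Si](C)(C)C(C)(C)C)c(O[Si](C)(C)C(C)(C)C)c3)c(=O)c12
F3 | step 8 | 6-allyl ortho-dienone (6H-chromene-4,5-dione tautomer, not isolated) | C=CCC1C(=O)C2=C(OC=C(c3ccc(O[Si](C)(C)C(C)(C)C)c(O[Si](C)(C)C(C)(C)C)c3)C2=O)C=C1O[Si](C)(C)C(C)(C)C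
F4 | step 8 | 6-allylorobol 7,3',4'-tris(TBS) ether | C=CCc1c(O[Si](C)(C)C(C)(C)C)cc2occ(-c3ccc(O[Si](C)(C)C(C)(C)C)c(O[Si](C)(C)C(C)(C)C)c3)c(=O)c2c1O
F5 | step 8 | 6-[(E)-3-methyl-4-oxobut-2-enyl]orobol 7,3',4'-tris(TBS) ether | O=C/C(C)=C/Cc1c(O[Si](C)(C)C(C)(C)C)cc2occ(-c3ccc(O[Si](C)(C)C(C)(C)C)c(O[Si](C)(C)C(C)(C)C)c3)c(=O)c2c1O
F6 | step 8 | 5-O-prenyl ether of F5 | O=C/C(C)=C/Cc1c(O[Si](C)(C)C(C)(C)C)cc2occ(-c3ccc(O[Si](C)(C)C(C)(C)C)c(O[Si](C)(C)C(C)(C)C)c3)c(=O)c2c1OCC=C(C)C
F7 | step 8 | 6,6-disubstituted ortho-dienone (not isolated) | C=CC(C)(C)C1(C/C=C(\C)C=O)C(=O)C2=C(OC=C(c3ccc(O[Si](C)(C)C(C)(C)C)c(O[Si](C)(C)C(C)(C)C)c3)C2=O)C=C1O[Si](C)(C)C(C)(C)C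
F8 | step 8 | 8-prenyl para-dienone (not isolated) | CC(C)=CCC1C(O[Si](C)(C)C(C)(C)C)=C(C/C=C(\C)C=O)C(=O)C2=C1OC=C(c1ccc(O[Si](C)(C)C(C)(C)C)c(O[Si](C)(C)C(C)(C)C)c1)C2=O
F9 | step 8 | 6-[(E)-3-methyl-4-oxobut-2-enyl]-8-prenylorobol 7,3',4'-tris(TBS) ether | O=C/C(C)=C/Cc1c(O[Si](C)(C)C(C)(C)C)c(CC=C(C)C)c2occ(-c3ccc(O[Si](C)(C)C(C)(C)C)c(O[Si](C)(C)C(C)(C)C)c3)c(=O)c2c1O
F10 | step 4 | 6-iodoorobol 7,3',4'-tris(TBS) ether | Ic1c(O[Si](C)(C)C(C)(C)C)cc2occ(-c3ccc(O[Si](C)(C)C(C)(C)C)c(O[Si](C)(C)C(C)(C)C)c3)c(=O)c2c1O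
F11 | step 4 | 8-bromo-6-iodoorobol 7,3',4'-tris(TBS) ether | Ic1c(O[Si](C)(C)C(C)(C)C)c(Br)c2occ(-c3ccc(O[Si](C)(C)C(C)(C)C)c(O[Si](C)(C)C(C)(C)C)c3)c(=O)c2c1O
F12 | step 4 | 6-allyl-8-bromoorobol 7,3',4'-tris(TBS) ether | C=CCc1c(O[Si](C)(C)C(C)(C)C)c(Br)c2occ(-c3ccc(O[Si](C)(C)C(C)(C)C)c(O[Si](C)(C)C(C)(C)C)c3)c(=O)c2c1O
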